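The target is cut at its ester and at the styryl double bond, leaving an anti 1,3-diol masked as a trans 1,3-dioxan-2-one (C1 = carbinol carbon, C2 = adjacent methine, C3 = acyloxymethyl carbon). That ring is made by anodic oxidation of the C1–H bond, which is benzylic to the 4-methoxyphenyl ring. Because the C3 oxygen and C1 are 1,3-related, a tert-butyl carbonate on C3 can trap the C1 cation through its carbonyl oxygen. One electrolysis thus forms the C1–O bond, the six-membered ring and the C1 stereocentre, directed by C2. The precursor is the tert-butyl carbonate of (R)-2-(4-methoxybenzyl)pent-4-en-1-ol; the oxidisable dimethoxystyryl group and the Z ester are added afterwards.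

Key step: step 5

Remark: (R)-9 and trans-(4S,5S)-12 carry the spatial arrangement of the (1S,2S) target (the C2 descriptor changes only through priorities); the (R)-4-benzyl auxiliary is the enantiomer that leads to (R)-9, and a hindered pyridine is chosen as electrolysis buffer because unhindered pyridines can be N-alkylated by benzylic cations.

Step 1
Reactants: 1 3-(4-methoxyphenyl)propanoic acid; 2 (R)-4-benzyl-1,3-oxazolidin-2-one
Product: 4 (R)-4-benzyl-3-[3-(4-methoxyphenyl)propanoyl]-1,3-oxazolidin-2-one, via mixed pivalic anhydride 3 (not isolated)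
Conditions: PivCl, Et3N, THF, −20 °C; then LiCl, 2, −20 °C to rt
Reagents that add atoms: none
Why: Mixed-anhydride N-acylation of an oxazolidinone, in which the hindered pivaloyl carbonyl steers the LiCl-activated oxazolidinone onto the arylpropanoyl carbonyl.

Step 2
Reactants: 4 (R)-4-benzyl-3-[3-(4-methoxyphenyl)propanoyl]-1,3-oxazolidin-2-one; 5 allyl bromide
Product: 7 (R)-4-benzyl-3-[(2R)-2-(4-methoxybenzyl)pent-4-enoyl]-1,3-oxazolidin-2-one, via sodium Z-enolate 6 (not isolated)
Conditions: NaN(SiMe3)2, THF, −78 °C; allyl bromide, −78 to −40 °C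
Reagents that add atoms: none
Why: Evans asymmetric alkylation, in which the chelated Z sodium enolate is allylated on the face away from the benzyl group of the (R)-auxiliary, which should set C2 as R.

Step 3
Reactants: 7 (R)-4-benzyl-3-[(2R)-2-(4-methoxybenzyl)pent-4-enoyl]-1,3-oxazolidin-2-one
Product: 8 (2R)-2-(4-methoxybenzyl)pent-4-en-1-ol
Conditions: LiBH4, MeOH (1 equiv), Et2O, 0 °C; aq. NaOH work-up
Reagents that add atoms: none
Why: Reductive cleavage of the N-acyloxazolidinone by hydride attack on the exocyclic carbonyl should release the primary alcohol and the auxiliary without touching the alkene or the C2 centre.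

Step 4
Reactants: 8 (2R)-2-(4-methoxybenzyl)pent-4-en-1-ol
Product: 9 tert-butyl (2R)-2-(4-methoxybenzyl)pent-4-enyl carbonate
Conditions: Boc2O, DMAP (cat.), MeCN, rt
Reagents that add atoms: di-tert-butyl dicarbonate, CC(C)(C)OC(=O)OC(=O)OC(C)(C)C
Why: DMAP-catalysed tert-butoxycarbonylation of an unhindered primary alcohol installs the carbonate whose carbonyl oxygen later serves as the internal nucleophile.

Step 5
Reactants: 9 tert-butyl (2R)-2-(4-methoxybenzyl)pent-4-enyl carbonate
Product: 12 trans-(4S,5S)-4-(4-methoxyphenyl)-5-(prop-2-enyl)-1,3-dioxan-2-one, via benzylic cation 10 (not isolated), via 2-tert-butoxy-1,3-dioxan-2-ylium ion 11 (not isolated)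
Conditions: graphite anode, Pt cathode, undivided cell, constant current (about 2.2 F per mol), Bu4NBF4, CH2Cl2/(CF3)2CHOH 9:1, 2,6-di-tert-butylpyridine (2 equiv), 0 °C
Reagents that add atoms: none
Why: Proposed new method: the anisole ring of 9 is the only group oxidised at the working potential, so electron loss, deprotonation of the radical cation at C1 and a second electron loss should give the quinoid 4-methoxybenzylic cation 10, which the carbonate carbonyl oxygen captures to give ion 11, and 11 sheds isobutene to leave 12 while the protons are reduced to H2 at the cathode. The closest known reaction types are anodic benzylic C–H acyloxylation and lactonisation of 4-alkylanisoles, and the trapping of benzylic cations by internal tert-butyl carbonates when the cation is made with a quinone oxidant; running both in one electrolysis is the untested part. The ring closes in 6-exo-trig mode at the cationic carbon C1. The new C1 centre is controlled by the existing C2 centre, because a chair-like transition state with the aryl group on C1 and the allyl group on C2 both equatorial leads to the trans (4S,5S) ring, which is also the more stable isomer. The step needs site selectivity for C1–H over the allylic position and the alkene, secured by the 4-methoxy group that localises oxidation on its ring and by the high oxidation potential of a monosubstituted alkene; it must also stop after two electrons, which charge control and the electron-withdrawing carbonate oxygen on C1 of 12 should secure.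

Step 6
Reactants: 12 trans-(4S,5S)-4-(4-methoxyphenyl)-5-(prop-2-enyl)-1,3-dioxan-2-one; 13 3,4-dimethoxystyrene
Product: 14 trans-(4S,5S)-5-[(2E)-3-(3,4-dimethoxyphenyl)prop-2-enyl]-4-(4-methoxyphenyl)-1,3-dioxan-2-one
Conditions: 13 (3 equiv), second-generation Grubbs catalyst RuCl2(=CHPh)(H2IMes)(PCy3) (5 mol %), CH2Cl2, 40 °C
Reagents that add atoms: none
Why: Olefin cross metathesis of a terminal alkene with an excess of a styrene should give the E-styryl alkene under reversible exchange with loss of ethene, while the cyclic carbonate keeps both oxygens masked.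

Step 7
Reactants: 14 trans-(4S,5S)-5-[(2E)-3-(3,4-dimethoxyphenyl)prop-2-enyl]-4-(4-methoxyphenyl)-1,3-dioxan-2-one
Product: 15 (1S,2S)-2-[(2E)-3-(3,4-dimethoxyphenyl)prop-2-enyl]-1-(4-methoxyphenyl)propane-1,3-diol
Conditions: K2CO3, MeOH, rt
Reagents that add atoms: none
Why: Base-catalysed methanolysis (transesterification) of the cyclic carbonate should free the anti 1,3-diol without affecting either stereocentre or the alkene.

Step 8
Reactants: 16 (E)-but-2-enal (crotonaldehyde)
Product: 17 (Z)-2-iodobut-2-enal
Conditions: I2, K2CO3, DMAP (cat.), THF/H2O 1:1, rt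
Reagents that add atoms: iodine, II
Why: α-Iodination of an enal by a Baylis–Hillman-type sequence (conjugate addition of DMAP, iodination of the enolate, E1cB loss of DMAP) should give the isomer with the methyl group trans to the formyl group, which is Z.

Step 9
Reactants: 17 (Z)-2-iodobut-2-enal
Product: 18 (Z)-2-iodobut-2-en-1-ol
Conditions: NaBH4, CeCl3·7H2O, MeOH, 0 °C
Reagents that add atoms: none
Why: Luche 1,2-reduction of the enal should leave the vinyl iodide and the alkene geometry untouched.

Step 10
Reactants: 18 (Z)-2-iodobut-2-en-1-ol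
Product: 19 tert-butyl{[(Z)-2-iodobut-2-enyl]oxy}dimethylsilane
Conditions: TBSCl, imidazole, CH2Cl2, 0 °C to rt
Reagents that add atoms: tert-butyldimethylsilyl chloride, CC(C)(C)[Si](C)(C)Cl
Why: Imidazole-mediated silylation of a primary allylic alcohol is routine and gives a group that fluoride removes at the end.

Step 11
Reactants: 19 tert-butyl{[(Z)-2-iodobut-2-enyl]oxy}dimethylsilane
Product: 21 (Z)-2-{[(tert-butyldimethylsilyl)oxy]methyl}but-2-enoic acid, via alkenyllithium 20 (not isolated)
Conditions: t-BuLi (2.1 equiv), Et2O, −78 °C; CO2, −78 °C; aq. HCl to pH 3, 0 °C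
Reagents that add atoms: carbon dioxide, O=C=O
Why: Iodine–lithium exchange at −78 °C should give a configurationally stable alkenyllithium that is carboxylated with retention, so the methyl group ends cis to the carboxyl group (Z acid).

Step 12
Reactants: 21 (Z)-2-{[(tert-butyldimethylsilyl)oxy]methyl}but-2-enoic acid; 15 (1S,2S)-2-[(2E)-3-(3,4-dimethoxyphenyl)prop-2-enyl]-1-(4-methoxyphenyl)propane-1,3-diol
Product: 23 [(2S,4E)-5-(3,4-dimethoxyphenyl)-2-[(S)-hydroxy(4-methoxyphenyl)methyl]pent-4-enyl] (2Z)-2-{[(tert-butyldimethylsilyl)oxy]methyl}but-2-enoate, via Yamaguchi mixed anhydride 22 (not isolated)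
Conditions: 21, 2,4,6-Cl3C6H2COCl, Et3N, toluene, rt; then 15, DMAP (0.3 equiv), 0 °C
Reagents that add atoms: none
Why: Yamaguchi esterification, in which the preformed mixed anhydride should acylate the unhindered primary hydroxyl much faster than the branched benzylic secondary one, and low temperature with substoichiometric DMAP limits Z to E isomerisation.

Step 13
Reactants: 23 [(2S,4E)-5-(3,4-dimethoxyphenyl)-2-[(S)-hydroxy(4-methoxyphenyl)methyl]pent-4-enyl] (2Z)-2-{[(tert-butyldimethylsilyl)oxy]methyl}but-2-enoate
Product: 24 [(2S,4E)-5-(3,4-dimethoxyphenyl)-2-[(S)-hydroxy(4-methoxyphenyl)methyl]pent-4-enyl] (2Z)-2-(hydroxymethyl)but-2-enoate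
Conditions: Bu4NF, AcOH (1:1), THF, 0 °C to rt
Reagents that add atoms: none
Why: Fluoride-mediated cleavage of the primary silyl ether, buffered with acetic acid, should avoid acyl migration and base-induced ester cleavage.

Compound list
1 | 3-(4-methoxyphenyl)propanoic acid | COc1ccc(CCC(=O)O)cc1 | starting material
2 | (R)-4-benzyl-1,3-oxazolidin-2-one | O=C1N[C@H](Cc2ccccc2)CO1 | starting material
3 | 3-(4-methoxyphenyl)propanoic pivalic anhydride | COc1ccc(CCC(=O)OC(=O)C(C)(C)C)cc1 | intermediate
4 | (R)-4-benzyl-3-[3-(4-methoxyphenyl)propanoyl]-1,3-oxazolidin-2-one | COc1ccc(CCC(=O)N2[C@H](Cc3ccccc3)COC2=O)cc1 | intermediate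
5 | allyl bromide | C=CCBr | starting material
6 | sodium Z-enolate of 4 | COc1ccc(C/C=C(\[O-])N2[C@H](Cc3ccccc3)COC2=O)cc1.[Na+] | intermediate
7 | (R)-4-benzyl-3-[(2R)-2-(4-methoxybenzyl)pent-4-enoyl]-1,3-oxazolidin-2-one | C=CC[C@H](Cc1ccc(OC)cc1)C(=O)N1[C@H](Cc2ccccc2)COC1=O | intermediate
8 | (2R)-2-(4-methoxybenzyl)pent-4-en-1-ol | C=CC[C@H](Cc1ccc(OC)cc1)CO | intermediate
9 | tert-butyl (2R)-2-(4-methoxybenzyl)pent-4-enyl carbonate | CC(C)(C)OC(=O)OC[C@H](CC=C)Cc1ccc(OC)cc1 | intermediate
10 | 4-methoxybenzylic cation at C1 of 9 (C2 unchanged) | CC(C)(C)OC(=O)OC[C@H](CC=C)[CH+]c1ccc(OC)cc1 | intermediate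
11 | (4S,5S)-2-tert-butoxy-4-(4-methoxyphenyl)-5-(prop-2-enyl)-1,3-dioxan-2-ylium ion | CC(C)(C)OC1OC[C@H](CC=C)[C@@H](c2ccc(OC)cc2)[O+]=1 | intermediate
12 | trans-(4S,5S)-4-(4-methoxyphenyl)-5-(prop-2-enyl)-1,3-dioxan-2-one | O=C1OC[C@H](CC=C)[C@@H](c2ccc(OC)cc2)O1 | intermediate
13 | 3,4-dimethoxystyrene | C=Cc1ccc(OC)c(OC)c1 | starting material
14 | trans-(4S,5S)-5-[(2E)-3-(3,4-dimethoxyphenyl)prop-2-enyl]-4-(4-methoxyphenyl)-1,3-dioxan-2-one | O=C1OC[C@H](C/C=C/c2ccc(OC)c(OC)c2)[C@@H](c2ccc(OC)cc2)O1 | intermediate
15 | (1S,2S)-2-[(2E)-3-(3,4-dimethoxyphenyl)prop-2-enyl]-1-(4-methoxyphenyl)propane-1,3-diol | OC[C@H](C/C=C/c1ccc(OC)c(OC)c1)[C@H](O)c1ccc(OC)cc1 | intermediate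
16 | (E)-but-2-enal (crotonaldehyde) | C/C=C/C=O | starting material
17 | (Z)-2-iodobut-2-enal | C/C=C(\I)C=O | intermediate
18 | (Z)-2-iodobut-2-en-1-ol | C/C=C(\I)CO | intermediate
19 | tert-butyl{[(Z)-2-iodobut-2-enyl]oxy}dimethylsilane | C/C=C(\I)CO[Si](C)(C)C(C)(C)C | intermediate
20 | (E)-1-[(tert-butyldimethylsilyl)oxy]but-2-en-2-yllithium (methyl cis to lithium) | C/C=C(\[Li])CO[Si](C)(C)C(C)(C)C | intermediate
21 | (Z)-2-{[(tert-butyldimethylsilyl)oxy]methyl}but-2-enoic acid | C/C=C(/CO[Si](C)(C)C(C)(C)C)C(=O)O | intermediate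
22 | (Z)-2-{[(tert-butyldimethylsilyl)oxy]methyl}but-2-enoic 2,4,6-trichlorobenzoic anhydride | C/C=C(/CO[Si](C)(C)C(C)(C)C)C(=O)OC(=O)c1c(Cl)cc(Cl)cc1Cl | intermediate
23 | [(2S,4E)-5-(3,4-dimethoxyphenyl)-2-[(S)-hydroxy(4-methoxyphenyl)methyl]pent-4-enyl] (2Z)-2-{[(tert-butyldimethylsilyl)oxy]methyl}but-2-enoate | C/C=C(/CO[Si](C)(C)C(C)(C)C)C(=O)OC[C@H](C/C=C/c1ccc(OC)c(OC)c1)[C@H](O)c1ccc(OC)cc1 | intermediate
24 | [(2S,4E)-5-(3,4-dimethoxyphenyl)-2-[(S)-hydroxy(4-methoxyphenyl)methyl]pent-4-enyl] (2Z)-2-(hydroxymethyl)but-2-enoate | C/C=C(/CO)C(=O)OC[C@H](C/C=C/c1ccc(OC)c(OC)c1)[C@H](O)c1ccc(OC)cc1 | target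

Total step count: 13. Longest linear sequence: 9 steps (steps 1 to 7, 12 and 13); the acid branch (steps 8 to 11) joins at step 12.

Steps most likely to fail

1. Step 5 (proposed new method). The benzylic cation may be intercepted by hexafluoroisopropanol or by the electrolyte anion instead of by the carbonate, oxidation may continue at C1, acid formed near the anode may strip the tert-butoxycarbonyl group, or the closure may show low trans selectivity. The fallback uses only known chemistry and sets both centres without C–H oxidation. It sets out from allyl bromide 5 and commercial ethyl 3-(4-methoxyphenyl)-3-oxopropanoate. Noyori asymmetric hydrogenation (RuCl2[(R)-BINAP], H2, EtOH) should give ethyl (3S)-3-hydroxy-3-(4-methoxyphenyl)propanoate F1. Fráter–Seebach alkylation of its dianion (LiN(iPr)2, 2.2 equiv, THF, −50 to −20 °C) with 5 should give the anti product ethyl (2R)-2-[(S)-hydroxy(4-methoxyphenyl)methyl]pent-4-enoate F2, the allyl group entering anti to the aryl carbinol substituent of the chelated dianion. LiAlH4 in THF should then give (1S,2S)-1-(4-methoxyphenyl)-2-(prop-2-enyl)propane-1,3-diol F3, and 1,1'-carbonyldiimidazole closes the cyclic carbonate, so the fallback comes back to the route at 12.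

2. Step 12. Acylation may also occur at the secondary hydroxyl or at both hydroxyls, and the activated acid may isomerise from Z to E through reversible conjugate addition of DMAP. The fallback forms the ester without an activated acyl donor: it sets out from vinyl iodide 19 and diol 15 and joins them by palladium-catalysed alkoxycarbonylation (PdCl2(PPh3)2, CO at 1 atm, Et3N, DMF, 50 °C). Oxidative addition and CO insertion keep the alkene geometry, and the primary hydroxyl should intercept the acylpalladium species first. It comes back to the route at 23 and makes no new compound.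

3. Step 6. The electron-rich styrene may homodimerise to the stilbene, the catalyst may decompose before conversion is complete, or the double bond may migrate or form with incomplete E selectivity. The fallback attaches the aryl group by cross-coupling. It sets out from 12, which undergoes cross metathesis with vinylboronic acid pinacol ester (same ruthenium catalyst, CH2Cl2, 40 °C) to give trans-(4S,5S)-4-(4-methoxyphenyl)-5-[(2E)-3-(4,4,5,5-tetramethyl-1,3,2-dioxaborolan-2-yl)prop-2-enyl]-1,3-dioxan-2-one F4. Suzuki–Miyaura coupling of F4 with 4-bromo-1,2-dimethoxybenzene (Pd(dppf)Cl2, K3PO4, THF/H2O, 50 °C) then comes back to the route at 14.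

Further compounds
F1 | step 5 | ethyl (3S)-3-hydroxy-3-(4-methoxyphenyl)propanoate | CCOC(=O)C[C@H](O)c1ccc(OC)cc1
F2 | step 5 | ethyl (2R)-2-[(S)-hydroxy(4-methoxyphenyl)methyl]pent-4-enoate | CCOC(=O)[C@H](CC=C)[C@H](O)c1ccc(OC)cc1
F3 | step 5 | (1S,2S)-1-(4-methoxyphenyl)-2-(prop-2-enyl)propane-1,3-diol | OC[C@H](CC=C)[C@H](O)c1ccc(OC)cc1
F0 | step 12 | none | none
F4 | step 6 | trans-(4S,5S)-4-(4-methoxyphenyl)-5-[(2E)-3-(4,4,5,5-tetramethyl-1,3,2-dioxaborolan-2-yl)prop-2-enyl]-1,3-dioxan-2-one | O=C1OC[C@H](C/C=C/B2OC(C)(C)C(C)(C)O2)[C@@H](c2ccc(OC)cc2)O1
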